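## Structural features

The target is a germacranolide: a ten-membered carbocycle (C1–C10) fused across C6–C7 to an α-methylene-γ-butyrolactone (O on C6, C11 on C7, C12 carbonyl, C13 exo-methylene). C6, C7 and C8 are three contiguous stereocentres, all R. The lactone is trans-fused (the C5 and C8 ring bonds lie on opposite faces of the five-membered ring), and the C8 oxygen, esterified with (Z)-2-methylbut-2-enoic (angelic) acid, is syn to C6 when the chain C9–C8–C7–C11 is drawn in zigzag. Both ring alkenes, C4=C5 and C1=C10, are trisubstituted and cis within the ring (C3 cis to C6, C9 cis to C2). Each carries a hydroxymethyl group (C15 on C4, C14 on C10), whose priority makes both alkenes E in CIP terms. Fragile groups are the exo-methylene lactone (a Michael acceptor that can relactonise towards O8 under base while O8 is free), the angelate (isomerises to the tiglate when its carbonyl is activated next to nucleophiles), the two primary allylic alcohols and the doubly allylic C6–O bond. The real difficulty is closing a ten-membered ring that holds two cis trisubstituted alkenes while the C6/C7/C8 triad is set. The handle is that the C8 carbinol is homoallylic to the C11=C13 methylene through C7. The C7–C8 bond plus the exo-methylene is therefore the retron of an allyl metal addition to a C8 aldehyde with allylic transposition, the allyl unit being C13–C11=C7 of a 3-(bromomethyl)butenolide that already holds the lactone ring and C6.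

## Logic of the disconnections

**24 to 23.** No skeletal bond is cut; the O14–H and O15–H bonds are exchanged for O–Si bonds. The two primary allylic hydroxyls would compete with O8 in the esterification and would bind chromium in the ring closure, so they stay masked to the end. The gain is a last step that is a single deprotection. The demand is a desilylation that leaves the exo-methylene lactone and the Z ester untouched, which points to buffered HF and not to basic fluoride.

**23 to 21 and 22.** The C8–O bond is cut on the alkyl side, with inversion in mind. The ring closure is expected to give C8 with the configuration opposite to that of 24, so the ester is installed by a displacement at C8 that corrects the centre and acylates it in one operation. This strips the acyl group and leaves a free carbinol, the direct outcome of a carbonyl addition. The forward step must substitute a hindered ring carbinol without elimination and must use 22 only as a carboxylate nucleophile, so that its Z alkene is not isomerised.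

**21 to 19 (through 20).** The C7–C8 bond is cut, the alkene is moved back from C11=C13 to C7=C11 and C13 receives a bromide. This one cut removes the ten-membered ring, two stereocentres (C7, C8) and the exo-methylene together while the lactone stays intact. What is left is an open chain on a flat butenolide with C6 as the only stereocentre. The forward step must be γ-selective, intramolecular, non-basic and selective for one face of the butenolide and one face of the aldehyde. 19 carries tert-butyldiphenylsilyl groups on O14 and O15 in place of smaller trialkylsilyl groups, because O8 has to be unmasked beside them.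

**19 to 18 to 17.** No skeletal bond is cut; C8 goes back from aldehyde to alcohol to silyl ether. The β,γ-unsaturated aldehyde is prone to conjugation and cannot be carried, so it is made immediately before use. The demand is cleavage of one silyl ether out of three and an oxidation under neutral conditions in the presence of an allylic bromide and a butenolide with an acidic C6–H.

**17 to 16, then 16 to 14 and 15.** The C7=C11 alkene is cut (metathesis retron), then the O6–C12 acyl bond. The bromomethyl butenolide thereby reduces to a secondary bis-allylic alcohol and a purchasable acid. The forward steps must esterify without displacing the allylic bromide and must close a five-membered ring onto a 1,1-disubstituted electron-poor alkene, starting from the only monosubstituted alkene in 16.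

**14 to 13.** The C6–C7 bond is cut (vinyl anion plus enal). This is the only stereocentre set by reagent control, and removing it makes every earlier compound achiral. The demand is clean 1,2-addition with high enantioface selectivity (Si face), because no later stereocentre allows enrichment.

**13 to 12 to 11 to 10 to 9.** No skeletal bond is cut. C6 returns to a protected alcohol, and C14 and C15 return to the ester groups that controlled both alkene geometries. Three kinds of oxygen (O6, O8, O14/O15) get three orthogonal masks: an oxidatively cleaved benzyl-type ether, a small silyl ether and two bulky silyl ethers. The demands are 1,2-reduction of two enoates at once and clean orthogonality.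

**9 to 6 and 8; 8 to 1 and 7.** The C1=C10 alkene is cut (olefination retron), then the C9–C10 bond (alkylation of 1). This halves the chain. The forward olefination must be E-selective, so that the ester-derived C14 is trans to C2 and C9 is cis to C2.

**6 to 5; 5 to 3 and 4; 3 to 1 and 2.** The C1 aldehyde is masked as an acetal, the C4=C5 alkene is cut (second olefination retron) and the C3–C4 bond is cut (alkylation of 1). All carbons then come from 1 (twice), 2, 4 and 7. The forward olefination must again be E-selective (C3 cis to C6), and the O6 mask in 4 must survive the acid that frees C1.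

## Other disconnections considered

**Alternative 1:** The cut is the C5–C6 bond, taken together with the O6–C12 acyl bond. In the forward sense CrCl2 with catalytic NiCl2 would convert the C5 alkenyl iodide of the open-chain iodo aldehyde ester A1 into an alkenylchromium that adds to the C6 aldehyde. The C6 alkoxide would then close onto the C12 methyl ester to give the lactone macrocycle A2, which lacks only C13.
- In its favour: alkenyl halide–aldehyde couplings of this type are among the most dependable medium-ring closures, tolerate esters, ethers and silyl groups, and keep the C4=C5 geometry. The aldehyde is saturated and not β,γ-unsaturated. C7 and C8 are set beforehand in the open chain, so C8 arrives with its final configuration and no inversion is needed. On these last two points this plan is the better one.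
- Against it here: the C6 aldehyde of A1 is α-branched at C7 and has the C8 ether in the β-position, so epimerisation and β-elimination threaten. C6 would depend on macrocyclic diastereoselection in an open addition, whereas the chosen plan fixes C6 by reagent control before the ring exists. A2 still needs C13, and enolate methylenation requires strong base on a lactone that can relactonise.
- Comparison: structurally both plans close the ring at the lactone edge and both leave one of the three stereocentres to the closure (C6 there, C8 here), an equal risk. Mechanistically the alkenyl addition has the stronger record for ring closure, while the allyl addition has the better-defined chair transition state and delivers C13 and the exo-methylene in the same event. A2 is four operations from the target (methylenation, ether cleavage, acylation, desilylation) against two here, and A1 needs two acyclic stereocentres and a stereodefined alkenyl iodide, so the chosen plan should be shorter.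

**Alternative 2:** The cut is the C2–C3 bond. KN(SiMe3)2 would deprotonate C2 of the allylic phenyl sulfone in the lactone bromide A3, and the carbanion would displace the C3 allylic bromide to give the sulfonyl macrocycle A4 (either C2 epimer).
- In its favour: the new bond is the only sp3–sp3 bond of the ring that is remote from all stereocentres. The whole C6/C7/C8 triad would be built first on a small lactone, where relative control is easiest, and the ring closure sets no stereocentre at all. On that point it is the better plan. Sulfone carbanion alkylation is a proven way to close medium and large carbocycles.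
- Against it here: the lactone C11–H bonds are only a few pKa units less acidic than the sulfone, so enolate alkylation or condensation can compete. The allyl sulfone anion is ambident (α or γ), and the allylic bromide can react with or without transposition. Reductive removal of the allylic sulfone afterwards can shift or scramble the C1=C10 alkene and endangers the lactone.
- Comparison: structurally the chosen plan forms its ring bond where it also creates functionality, while this one forms a bond that leaves an extra group to delete. Mechanistically the sulfone route needs strong base, where the chromium closure is non-basic. After A4 five operations remain (desulfonylation, methylenation, ether cleavage, acylation, desilylation), so step economy favours the chosen plan.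

**Alternative 3:** The cuts are C8–C9 (made) and C1–C6 (broken) of an anionic oxy-Cope rearrangement. KH with 18-crown-6 would ionise the tertiary C6 alcohol of the cis-dialkenyl cyclohexenol A5, and the diene C8=C7–C6–C1–C10=C9 would rearrange to the enolate of the ten-membered dienone A6.
- In its favour: the step is unimolecular, so no high dilution is needed, and it is made irreversible by enolate formation. It expands a readily made six-membered ring and can pass chirality from the ring to C8 through an ordered chair. On ring-closure efficiency it is the better plan.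
- Against it here: the cis C1=C10 alkene arises only from the chair in which the C1–C2 ring bond is axial; the ring-flipped chair leads to the trans alkene, and the preference is not secured. A6 has no lactone. C6 and C7 would have to be set and C11–C13 attached on a flexible ten-membered enone, with regiochemistry of enolisation (C7 against the vinylogous C3 position) and facial selectivity both open.
- Comparison: structurally the chosen plan brings the lactone and C6 into the ring closure, whereas this plan postpones them. Mechanistically the pericyclic step is cleaner than an organometallic macrocyclisation. Roughly seven operations would follow A6 (alkylation at C7, ketone reduction, lactonisation, methylenation, ether cleavage, acylation, desilylation) against two here.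

Key step: step 15

Assumption: 2-[(4-methoxybenzyl)oxy]acetaldehyde (4) is treated as a purchasable aldehyde.

## Route

Step 1
Reactants: 1 triethyl phosphonoacetate; 2 2-(2-bromoethyl)-1,3-dioxolane
Product: 3 ethyl 2-(diethoxyphosphoryl)-4-(1,3-dioxolan-2-yl)butanoate (racemic; the centre is lost in step 2)
Conditions: NaH, THF/DMF, 0 °C; then 2, 60 °C
Reagents that add atoms: none
Why: C-alkylation of the sodium phosphonoacetate carbanion by a primary bromide (SN2) forms the C3–C4 bond; a slight excess of 1 limits dialkylation.

Step 2
Reactants: 3 ethyl 2-(diethoxyphosphoryl)-4-(1,3-dioxolan-2-yl)butanoate; 4 2-[(4-methoxybenzyl)oxy]acetaldehyde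
Product: 5 ethyl (2E)-2-[2-(1,3-dioxolan-2-yl)ethyl]-4-[(4-methoxybenzyl)oxy]but-2-enoate
Conditions: NaH, THF, 0 °C; then 4, 0 °C to rt
Reagents that add atoms: none
Why: Horner–Wadsworth–Emmons olefination; reversible addition of the stabilised carbanion should favour the E enoate (ester trans to C6), which places C3 cis to C6 as required for C4=C5; any Z isomer is removed by chromatography.

Step 3
Reactants: 5 ethyl (2E)-2-[2-(1,3-dioxolan-2-yl)ethyl]-4-[(4-methoxybenzyl)oxy]but-2-enoate
Product: 6 ethyl (2E)-4-[(4-methoxybenzyl)oxy]-2-(3-oxopropyl)but-2-enoate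
Conditions: 2 M HCl, THF, rt
Reagents that add atoms: water, O
Why: Acid hydrolysis of the dioxolane frees the C1 aldehyde; the enoate and the 4-methoxybenzyl ether tolerate dilute aqueous acid, which is why O6 carries this ether and not a silyl group.

Step 4
Reactants: 1 triethyl phosphonoacetate; 7 (2-bromoethoxy)(tert-butyl)dimethylsilane
Product: 8 ethyl 4-[(tert-butyldimethylsilyl)oxy]-2-(diethoxyphosphoryl)butanoate (racemic; the centre is lost in step 5)
Conditions: NaH, THF/DMF, 0 °C; then 7, Bu4NI (cat.), 60 °C
Reagents that add atoms: none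
Why: The same phosphonoacetate C-alkylation (SN2) forms the C9–C10 bond and brings in C8 as a silyl-protected primary alcohol.

Step 5
Reactants: 8 ethyl 4-[(tert-butyldimethylsilyl)oxy]-2-(diethoxyphosphoryl)butanoate; 6 ethyl (2E)-4-[(4-methoxybenzyl)oxy]-2-(3-oxopropyl)but-2-enoate
Product: 9 diethyl (2E,6E)-2-{2-[(tert-butyldimethylsilyl)oxy]ethyl}-6-{2-[(4-methoxybenzyl)oxy]ethylidene}hept-2-enedioate
Conditions: NaH, THF, 0 °C; then 6, 0 °C to rt
Reagents that add atoms: none
Why: Second Horner–Wadsworth–Emmons olefination, again expected to be E-selective, forms C1=C10 with the ester (future C14) trans to C2 and C9 cis to C2; the aldehyde reacts far faster than the existing enoate.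

Step 6
Reactants: 9 diethyl (2E,6E)-2-{2-[(tert-butyldimethylsilyl)oxy]ethyl}-6-{2-[(4-methoxybenzyl)oxy]ethylidene}hept-2-enedioate
Product: 10 (2E,6E)-2-{2-[(tert-butyldimethylsilyl)oxy]ethyl}-6-{2-[(4-methoxybenzyl)oxy]ethylidene}hept-2-ene-1,7-diol
Conditions: iBu2AlH (5 equiv), CH2Cl2, −78 to −20 °C; aq. potassium sodium tartrate
Reagents that add atoms: none
Why: 1,2-Reduction of both α,β-unsaturated esters gives the two allylic alcohols (C14, C15) without touching alkene geometry; the ethers are inert to the hydride.

Step 7
Reactants: 10 (2E,6E)-2-{2-[(tert-butyldimethylsilyl)oxy]ethyl}-6-{2-[(4-methoxybenzyl)oxy]ethylidene}hept-2-ene-1,7-diol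
Product: 11 (2E,6E)-1,7-bis[(tert-butyldiphenylsilyl)oxy]-2-{2-[(tert-butyldimethylsilyl)oxy]ethyl}-6-{2-[(4-methoxybenzyl)oxy]ethylidene}hept-2-ene
Conditions: TBDPSCl, imidazole, DMF, rt
Reagents that add atoms: tert-butyl(chloro)diphenylsilane, CC(C)(C)[Si](Cl)(c1ccccc1)c1ccccc1
Why: Silylation of both primary allylic alcohols; the bulky diphenylsilyl ethers resist the acid that later removes the smaller silyl group from O8.

Step 8
Reactants: 11 (2E,6E)-1,7-bis[(tert-butyldiphenylsilyl)oxy]-2-{2-[(tert-butyldimethylsilyl)oxy]ethyl}-6-{2-[(4-methoxybenzyl)oxy]ethylidene}hept-2-ene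
Product: 12 (2E,6E)-3,7-bis{[(tert-butyldiphenylsilyl)oxy]methyl}-9-[(tert-butyldimethylsilyl)oxy]nona-2,6-dien-1-ol
Conditions: DDQ, CH2Cl2/pH 7 buffer, 0 °C
Reagents that add atoms: none
Why: Oxidative cleavage of the 4-methoxybenzyl ether (hydride abstraction to the oxocarbenium ion, then hydrolysis) frees O6 alone; silyl ethers are unaffected under buffered conditions.

Step 9
Reactants: 12 (2E,6E)-3,7-bis{[(tert-butyldiphenylsilyl)oxy]methyl}-9-[(tert-butyldimethylsilyl)oxy]nona-2,6-dien-1-ol
Product: 13 (2E,6E)-3,7-bis{[(tert-butyldiphenylsilyl)oxy]methyl}-9-[(tert-butyldimethylsilyl)oxy]nona-2,6-dienal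
Conditions: MnO2, CH2Cl2, rt
Reagents that add atoms: none
Why: Heterogeneous allylic oxidation under neutral conditions gives the enal without E/Z isomerisation and without over-oxidation.

Step 10
Reactants: 13 (2E,6E)-3,7-bis{[(tert-butyldiphenylsilyl)oxy]methyl}-9-[(tert-butyldimethylsilyl)oxy]nona-2,6-dienal
Product: 14 (3S,4E,8E)-5,9-bis{[(tert-butyldiphenylsilyl)oxy]methyl}-11-[(tert-butyldimethylsilyl)oxy]undeca-1,4,8-trien-3-ol
Conditions: divinylzinc (from vinylmagnesium bromide and ZnCl2, magnesium salts precipitated with 1,4-dioxane), (−)-MIB [(2S)-3-exo-morpholinoisoborneol] (10 mol%), toluene, −20 to 0 °C; aq. NH4Cl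
Reagents that add atoms: divinylzinc, C=C[Zn]C=C
Why: Amino alcohol-catalysed enantioselective 1,2-addition of an alkenylzinc to an aldehyde; the zinc aminoalkoxide binds the enal and a second zinc reagent in a bimetallic six-membered transition state that should deliver vinyl to the Si face, as for aryl and alkenyl aldehydes, giving the 3S carbinol (C6 of the target).

Step 11
Reactants: 14 (3S,4E,8E)-5,9-bis{[(tert-butyldiphenylsilyl)oxy]methyl}-11-[(tert-butyldimethylsilyl)oxy]undeca-1,4,8-trien-3-ol; 15 2-(bromomethyl)acrylic acid
Product: 16 (3S,4E,8E)-5,9-bis{[(tert-butyldiphenylsilyl)oxy]methyl}-11-[(tert-butyldimethylsilyl)oxy]undeca-1,4,8-trien-3-yl 2-(bromomethyl)prop-2-enoate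
Conditions: DCC, DMAP (cat.), CH2Cl2, −10 to 0 °C
Reagents that add atoms: none
Why: Steglich esterification; the alcohol oxygen attacks the activated acyl group, so C6 keeps its configuration, and low temperature with only catalytic DMAP limits displacement of the allylic bromide.

Step 12
Reactants: 16 (3S,4E,8E)-5,9-bis{[(tert-butyldiphenylsilyl)oxy]methyl}-11-[(tert-butyldimethylsilyl)oxy]undeca-1,4,8-trien-3-yl 2-(bromomethyl)prop-2-enoate
Product: 17 (5R)-3-(bromomethyl)-5-[(1E,5E)-2,6-bis{[(tert-butyldiphenylsilyl)oxy]methyl}-8-[(tert-butyldimethylsilyl)oxy]octa-1,5-dien-1-yl]furan-2(5H)-one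
Conditions: second-generation Grubbs catalyst (10 mol%), CH2Cl2 (5 mM), reflux
Reagents that add atoms: none
Why: Ring-closing metathesis: the ruthenium alkylidene loads on the only monosubstituted alkene and closes onto the acrylate to form the five-membered butenolide (C7=C11) with loss of ethene, the trisubstituted alkenes being spectators; the descriptor at C6 changes to R only through CIP priorities.

Step 13
Reactants: 17 (5R)-3-(bromomethyl)-5-[(1E,5E)-2,6-bis{[(tert-butyldiphenylsilyl)oxy]methyl}-8-[(tert-butyldimethylsilyl)oxy]octa-1,5-dien-1-yl]furan-2(5H)-one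
Product: 18 (5R)-3-(bromomethyl)-5-[(1E,5E)-2,6-bis{[(tert-butyldiphenylsilyl)oxy]methyl}-8-hydroxyocta-1,5-dien-1-yl]furan-2(5H)-one
Conditions: CSA (cat.), MeOH/CH2Cl2 (1:1), 0 °C
Reagents that add atoms: none
Why: Acid-catalysed methanolysis removes the unhindered primary dimethylsilyl ether much faster than the diphenylsilyl ethers; the absence of base protects the acidic C6–H of the butenolide and the allylic bromide.

Step 14
Reactants: 18 (5R)-3-(bromomethyl)-5-[(1E,5E)-2,6-bis{[(tert-butyldiphenylsilyl)oxy]methyl}-8-hydroxyocta-1,5-dien-1-yl]furan-2(5H)-one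
Product: 19 (5R)-3-(bromomethyl)-5-[(1E,5E)-2,6-bis{[(tert-butyldiphenylsilyl)oxy]methyl}-8-oxoocta-1,5-dien-1-yl]furan-2(5H)-one
Conditions: Dess–Martin periodinane, NaHCO3, CH2Cl2, 0 °C to rt; filtered through a short silica pad and used at once
Reagents that add atoms: none
Why: Dess–Martin oxidation under buffered neutral conditions gives the C8 aldehyde without moving C1=C10 into conjugation and without deprotonating C6.

Step 15
Reactants: 19 (5R)-3-(bromomethyl)-5-[(1E,5E)-2,6-bis{[(tert-butyldiphenylsilyl)oxy]methyl}-8-oxoocta-1,5-dien-1-yl]furan-2(5H)-one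
Product: 21 (3aR,4S,6E,10E,11aR)-6,10-bis{[(tert-butyldiphenylsilyl)oxy]methyl}-4-hydroxy-3-methylidene-3a,4,5,8,9,11a-hexahydrocyclodeca[b]furan-2(3H)-one (the 8S carbinol in germacrane numbering), via allylchromium dichloride 20 (not isolated)
Conditions: CrCl2 (8 equiv), degassed THF, rt, 19 added by syringe pump over 10 h (final 2 mM); aq. NH4Cl
Reagents that add atoms: none
Why: Two divalent chromium ions reduce the C13–Br bond by successive one-electron transfers to the trivalent allylchromium 20, σ-bound at C13. Its chromium binds the C8 aldehyde oxygen and the carbon–carbon bond forms at the γ-carbon C7 through a six-membered chair (Zimmerman–Traxler) transition state, so the alkene shifts to C11=C13. This is the Nozaki–Hiyama allylation known for 2-(alkoxycarbonyl)allyl bromides and 3-(bromomethyl)butenolides, here run intramolecularly. The ten-membered carbocycle closes by attack of C7 on the carbonyl carbon with the C=O bond outside the new ring (10-exo-trig), the lactone being preformed and merely becoming fused. C7 is controlled by C6: the aldehyde should add to the butenolide face opposite the C5 chain, which gives the trans ring fusion (7R). C8 is controlled by the chair: the ring holds C6 trans to C13 on the allyl unit (an E-crotyl-type reagent), and with the C9 chain equatorial the anti adduct, the 8S carbinol, is expected. γ-Selectivity follows from the closed transition state, and ring closure over oligomerisation is secured by slow addition at high dilution and by the two cis alkenes, which fold the chain. The non-basic medium keeps C6 from epimerising, the aldehyde from conjugating and the lactone from migrating to O8.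

Step 16
Reactants: 21 (3aR,4S,6E,10E,11aR)-6,10-bis{[(tert-butyldiphenylsilyl)oxy]methyl}-4-hydroxy-3-methylidene-3a,4,5,8,9,11a-hexahydrocyclodeca[b]furan-2(3H)-one; 22 angelic acid [(2Z)-2-methylbut-2-enoic acid]
Product: 23 (3aR,4R,6E,10E,11aR)-6,10-bis{[(tert-butyldiphenylsilyl)oxy]methyl}-3-methylidene-2-oxo-2,3,3a,4,5,8,9,11a-octahydrocyclodeca[b]furan-4-yl (2Z)-2-methylbut-2-enoate
Conditions: PPh3, DIAD, toluene, 0 °C (betaine preformed); then 22 and 21, 0 °C to rt
Reagents that add atoms: none
Why: Mitsunobu esterification: O8 is activated as the alkoxyphosphonium ion and displaced by the angelate anion from the rear (SN2), inverting C8 from S to R; the acid is never activated at its carbonyl, so the Z alkene should survive, and preforming the betaine keeps free phosphine away from the methylene lactone.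

Step 17
Reactants: 23 (3aR,4R,6E,10E,11aR)-6,10-bis{[(tert-butyldiphenylsilyl)oxy]methyl}-3-methylidene-2-oxo-2,3,3a,4,5,8,9,11a-octahydrocyclodeca[b]furan-4-yl (2Z)-2-methylbut-2-enoate
Product: 24 (3aR,4R,6E,10E,11aR)-6,10-bis(hydroxymethyl)-3-methylidene-2-oxo-2,3,3a,4,5,8,9,11a-octahydrocyclodeca[b]furan-4-yl (2Z)-2-methylbut-2-enoate (CNP0182172.4)
Conditions: HF·pyridine, pyridine, THF, 0 °C to rt
Reagents that add atoms: none
Why: Fluoride attacks silicon and cleaves both Si–O bonds under buffered, weakly acidic conditions, which should avoid conjugate addition to the methylene lactone, acyl migration from O8 and isomerisation of the angelate.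

## Compound list

1 | triethyl phosphonoacetate | CCOC(=O)CP(=O)(OCC)OCC | starting material
2 | 2-(2-bromoethyl)-1,3-dioxolane | BrCCC1OCCO1 | starting material
3 | ethyl 2-(diethoxyphosphoryl)-4-(1,3-dioxolan-2-yl)butanoate (racemic) | CCOC(=O)C(CCC1OCCO1)P(=O)(OCC)OCC | intermediate
4 | 2-[(4-methoxybenzyl)oxy]acetaldehyde | O=CCOCc1ccc(OC)cc1 | starting material
5 | ethyl (2E)-2-[2-(1,3-dioxolan-2-yl)ethyl]-4-[(4-methoxybenzyl)oxy]but-2-enoate | COc1ccc(COC/C=C(/C(=O)OCC)CCC2OCCO2)cc1 | intermediate
6 | ethyl (2E)-4-[(4-methoxybenzyl)oxy]-2-(3-oxopropyl)but-2-enoate | COc1ccc(COC/C=C(/C(=O)OCC)CCC=O)cc1 | intermediate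
7 | (2-bromoethoxy)(tert-butyl)dimethylsilane | BrCCO[Si](C)(C)C(C)(C)C | starting material
8 | ethyl 4-[(tert-butyldimethylsilyl)oxy]-2-(diethoxyphosphoryl)butanoate (racemic) | CCOC(=O)C(CCO[Si](C)(C)C(C)(C)C)P(=O)(OCC)OCC | intermediate
9 | diethyl (2E,6E)-2-{2-[(tert-butyldimethylsilyl)oxy]ethyl}-6-{2-[(4-methoxybenzyl)oxy]ethylidene}hept-2-enedioate | COc1ccc(COC/C=C(/C(=O)OCC)CC/C=C(/C(=O)OCC)CCO[Si](C)(C)C(C)(C)C)cc1 | intermediate
10 | (2E,6E)-2-{2-[(tert-butyldimethylsilyl)oxy]ethyl}-6-{2-[(4-methoxybenzyl)oxy]ethylidene}hept-2-ene-1,7-diol | COc1ccc(COC/C=C(/CO)CC/C=C(/CO)CCO[Si](C)(C)C(C)(C)C)cc1 | intermediate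
11 | (2E,6E)-1,7-bis[(tert-butyldiphenylsilyl)oxy]-2-{2-[(tert-butyldimethylsilyl)oxy]ethyl}-6-{2-[(4-methoxybenzyl)oxy]ethylidene}hept-2-ene | COc1ccc(COC/C=C(/CO[Si](c2ccccc2)(c2ccccc2)C(C)(C)C)CC/C=C(/CO[Si](c2ccccc2)(c2ccccc2)C(C)(C)C)CCO[Si](C)(C)C(C)(C)C)cc1 | intermediate
12 | (2E,6E)-3,7-bis{[(tert-butyldiphenylsilyl)oxy]methyl}-9-[(tert-butyldimethylsilyl)oxy]nona-2,6-dien-1-ol | OC/C=C(/CO[Si](c1ccccc1)(c1ccccc1)C(C)(C)C)CC/C=C(/CO[Si](c1ccccc1)(c1ccccc1)C(C)(C)C)CCO[Si](C)(C)C(C)(C)C | intermediate
13 | (2E,6E)-3,7-bis{[(tert-butyldiphenylsilyl)oxy]methyl}-9-[(tert-butyldimethylsilyl)oxy]nona-2,6-dienal | O=C/C=C(/CO[Si](c1ccccc1)(c1ccccc1)C(C)(C)C)CC/C=C(/CO[Si](c1ccccc1)(c1ccccc1)C(C)(C)C)CCO[Si](C)(C)C(C)(C)C | intermediate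
14 | (3S,4E,8E)-5,9-bis{[(tert-butyldiphenylsilyl)oxy]methyl}-11-[(tert-butyldimethylsilyl)oxy]undeca-1,4,8-trien-3-ol | O[C@H](/C=C(/CO[Si](c1ccccc1)(c1ccccc1)C(C)(C)C)CC/C=C(/CO[Si](c1ccccc1)(c1ccccc1)C(C)(C)C)CCO[Si](C)(C)C(C)(C)C)C=C | intermediate
15 | 2-(bromomethyl)acrylic acid | C=C(CBr)C(=O)O | starting material
16 | (3S,4E,8E)-5,9-bis{[(tert-butyldiphenylsilyl)oxy]methyl}-11-[(tert-butyldimethylsilyl)oxy]undeca-1,4,8-trien-3-yl 2-(bromomethyl)prop-2-enoate | C=C(CBr)C(=O)O[C@H](/C=C(/CO[Si](c1ccccc1)(c1ccccc1)C(C)(C)C)CC/C=C(/CO[Si](c1ccccc1)(c1ccccc1)C(C)(C)C)CCO[Si](C)(C)C(C)(C)C)C=C | intermediate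
17 | (5R)-3-(bromomethyl)-5-[(1E,5E)-2,6-bis{[(tert-butyldiphenylsilyl)oxy]methyl}-8-[(tert-butyldimethylsilyl)oxy]octa-1,5-dien-1-yl]furan-2(5H)-one | O=C1O[C@H](/C=C(/CO[Si](c2ccccc2)(c2ccccc2)C(C)(C)C)CC/C=C(/CO[Si](c2ccccc2)(c2ccccc2)C(C)(C)C)CCO[Si](C)(C)C(C)(C)C)C=C1CBr | intermediate
18 | (5R)-3-(bromomethyl)-5-[(1E,5E)-2,6-bis{[(tert-butyldiphenylsilyl)oxy]methyl}-8-hydroxyocta-1,5-dien-1-yl]furan-2(5H)-one | O=C1O[C@H](/C=C(/CO[Si](c2ccccc2)(c2ccccc2)C(C)(C)C)CC/C=C(/CO[Si](c2ccccc2)(c2ccccc2)C(C)(C)C)CCO)C=C1CBr | intermediate
19 | (5R)-3-(bromomethyl)-5-[(1E,5E)-2,6-bis{[(tert-butyldiphenylsilyl)oxy]methyl}-8-oxoocta-1,5-dien-1-yl]furan-2(5H)-one | O=C1O[C@H](/C=C(/CO[Si](c2ccccc2)(c2ccccc2)C(C)(C)C)CC/C=C(/CO[Si](c2ccccc2)(c2ccccc2)C(C)(C)C)CC=O)C=C1CBr | intermediate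
20 | allylchromium dichloride derived from 19 (Cr on C13; trivalent chromium, not isolated) | O=C1O[C@H](/C=C(/CO[Si](c2ccccc2)(c2ccccc2)C(C)(C)C)CC/C=C(/CO[Si](c2ccccc2)(c2ccccc2)C(C)(C)C)CC=O)C=C1C[Cr](Cl)Cl | intermediate
21 | (3aR,4S,6E,10E,11aR)-6,10-bis{[(tert-butyldiphenylsilyl)oxy]methyl}-4-hydroxy-3-methylidene-3a,4,5,8,9,11a-hexahydrocyclodeca[b]furan-2(3H)-one | C=C1C(=O)O[C@@H]2/C=C(/CO[Si](c3ccccc3)(c3ccccc3)C(C)(C)C)CC/C=C(/CO[Si](c3ccccc3)(c3ccccc3)C(C)(C)C)C[C@H](O)[C@@H]12 | intermediate
22 | angelic acid, (2Z)-2-methylbut-2-enoic acid | C/C=C(/C)C(=O)O | starting material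
23 | (3aR,4R,6E,10E,11aR)-6,10-bis{[(tert-butyldiphenylsilyl)oxy]methyl}-3-methylidene-2-oxo-2,3,3a,4,5,8,9,11a-octahydrocyclodeca[b]furan-4-yl (2Z)-2-methylbut-2-enoate | C=C1C(=O)O[C@@H]2/C=C(/CO[Si](c3ccccc3)(c3ccccc3)C(C)(C)C)CC/C=C(/CO[Si](c3ccccc3)(c3ccccc3)C(C)(C)C)C[C@@H](OC(=O)/C(C)=C\C)[C@@H]12 | intermediate
24 | (3aR,4R,6E,10E,11aR)-6,10-bis(hydroxymethyl)-3-methylidene-2-oxo-2,3,3a,4,5,8,9,11a-octahydrocyclodeca[b]furan-4-yl (2Z)-2-methylbut-2-enoate | C=C1C(=O)O[C@@H]2/C=C(/CO)CC/C=C(/CO)C[C@@H](OC(=O)/C(C)=C\C)[C@@H]12 | target

## Step count and least certain steps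

Total: 17 steps. Longest linear sequence: 16 steps (steps 1–3 and 5–17); step 4 is the only side branch.

**Step 15 (key step).** The most likely failure is loss of control at C8. The transition state is part of a strained ten-membered ring, so the chair with the C9 chain equatorial may not be the one that closes, and the addition may take the opposite sense at C8. Fallback: starting again from 19, if the closure delivers the epimeric (3aR,4R)-carbinol F1, inversion is no longer wanted. F1 is then acylated with retention by the mixed anhydride of 22 and 2,4,6-trichlorobenzoic acid F2 (from 22, 2,4,6-trichlorobenzoyl chloride and Et3N in toluene, then F1 at 80 °C without DMAP, so that the Z acyl group is not isomerised). This returns to the route at 23.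

**Step 16.** The most likely failure is elimination in place of substitution. The activated O8 sits beside the ring-fusion carbon, so rear-side attack is slow and loss of the oxyphosphonium group with a proton from C9 or C7 can compete; reversible addition of the phosphine to the methylene lactone can also consume reagent. Fallback: from 21, chloromethanesulfonyl chloride and pyridine in CH2Cl2 at 0 °C give the chloromethanesulfonate F3, a small and very reactive leaving group. Cesium (2Z)-2-methylbut-2-enoate F4 (from 22 and Cs2CO3) with 18-crown-6 in toluene at 60 °C displaces it with inversion and returns to the route at 23.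

**Step 10.** The most likely failure is insufficient face discrimination on a β,β-disubstituted enal. No other stereocentre exists at that stage, so any erosion is carried through to 24 as lower enantiomeric purity. Fallback: from 13, enantioselective alkynylation with trimethylsilylacetylene, Me2Zn and a ProPhenol ligand (the enantiomer that adds to the Si face) gives the silylated propargylic alcohol F5. K2CO3 in MeOH removes the C-silyl group to give the terminal alkyne F6. Semi-hydrogenation (H2, Pd/CaCO3 poisoned with Pb(OAc)2, quinoline) stops at the vinyl group and returns to the route at 14.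

**Step 12.** The most likely failure is slow closure onto the 1,1-disubstituted electron-poor acrylate, with catalyst decay and, on prolonged heating, loss of the allylic bromide or metathesis at a trisubstituted alkene. Fallback: from 14, acryloyl chloride and iPr2NEt give the acrylate F7. A Morita–Baylis–Hillman reaction with formaldehyde (DABCO, aqueous 1,4-dioxane) gives the 2-(hydroxymethyl)acrylate F8. Ring-closing metathesis with the same catalyst, now without the bromide and with a free allylic hydroxyl that should assist, gives the 3-(hydroxymethyl)butenolide F9. CBr4 and PPh3 then convert the alcohol into the bromide and return to the route at 17.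

## Further compounds

F1 | step 15 | (3aR,4R,6E,10E,11aR)-6,10-bis{[(tert-butyldiphenylsilyl)oxy]methyl}-4-hydroxy-3-methylidene-3a,4,5,8,9,11a-hexahydrocyclodeca[b]furan-2(3H)-one (C8 epimer of 21) | C=C1C(=O)O[C@@H]2/C=C(/CO[Si](c3ccccc3)(c3ccccc3)C(C)(C)C)CC/C=C(/CO[Si](c3ccccc3)(c3ccccc3)C(C)(C)C)C[C@@H](O)[C@@H]12
F2 | step 15 | (2Z)-2-methylbut-2-enoic 2,4,6-trichlorobenzoic anhydride | C/C=C(/C)C(=O)OC(=O)c1c(Cl)cc(Cl)cc1Cl
F3 | step 16 | (3aS,4S,6E,10E,11aR)-6,10-bis{[(tert-butyldiphenylsilyl)oxy]methyl}-3-methylidene-2-oxo-2,3,3a,4,5,8,9,11a-octahydrocyclodeca[b]furan-4-yl chloromethanesulfonate | C=C1C(=O)O[C@@H]2/C=C(/CO[Si](c3ccccc3)(c3ccccc3)C(C)(C)C)CC/C=C(/CO[Si](c3ccccc3)(c3ccccc3)C(C)(C)C)C[C@H](OS(=O)(=O)CCl)[C@@H]12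
F4 | step 16 | cesium (2Z)-2-methylbut-2-enoate | C/C=C(/C)C(=O)[O-].[Cs+]
F5 | step 10 | (3R,4E,8E)-5,9-bis{[(tert-butyldiphenylsilyl)oxy]methyl}-11-[(tert-butyldimethylsilyl)oxy]-1-(trimethylsilyl)undeca-4,8-dien-1-yn-3-ol | O[C@H](/C=C(/CO[Si](c1ccccc1)(c1ccccc1)C(C)(C)C)CC/C=C(/CO[Si](c1ccccc1)(c1ccccc1)C(C)(C)C)CCO[Si](C)(C)C(C)(C)C)C#C[Si](C)(C)C
F6 | step 10 | (3R,4E,8E)-5,9-bis{[(tert-butyldiphenylsilyl)oxy]methyl}-11-[(tert-butyldimethylsilyl)oxy]undeca-4,8-dien-1-yn-3-ol | O[C@H](/C=C(/CO[Si](c1ccccc1)(c1ccccc1)C(C)(C)C)CC/C=C(/CO[Si](c1ccccc1)(c1ccccc1)C(C)(C)C)CCO[Si](C)(C)C(C)(C)C)C#C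
F7 | step 12 | (3S,4E,8E)-5,9-bis{[(tert-butyldiphenylsilyl)oxy]methyl}-11-[(tert-butyldimethylsilyl)oxy]undeca-1,4,8-trien-3-yl prop-2-enoate | C=CC(=O)O[C@H](/C=C(/CO[Si](c1ccccc1)(c1ccccc1)C(C)(C)C)CC/C=C(/CO[Si](c1ccccc1)(c1ccccc1)C(C)(C)C)CCO[Si](C)(C)C(C)(C)C)C=C
F8 | step 12 | (3S,4E,8E)-5,9-bis{[(tert-butyldiphenylsilyl)oxy]methyl}-11-[(tert-butyldimethylsilyl)oxy]undeca-1,4,8-trien-3-yl 2-(hydroxymethyl)prop-2-enoate | C=C(CO)C(=O)O[C@H](/C=C(/CO[Si](c1ccccc1)(c1ccccc1)C(C)(C)C)CC/C=C(/CO[Si](c1ccccc1)(c1ccccc1)C(C)(C)C)CCO[Si](C)(C)C(C)(C)C)C=C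
F9 | step 12 | (5R)-3-(hydroxymethyl)-5-[(1E,5E)-2,6-bis{[(tert-butyldiphenylsilyl)oxy]methyl}-8-[(tert-butyldimethylsilyl)oxy]octa-1,5-dien-1-yl]furan-2(5H)-one | O=C1O[C@H](/C=C(/CO[Si](c2ccccc2)(c2ccccc2)C(C)(C)C)CC/C=C(/CO[Si](c2ccccc2)(c2ccccc2)C(C)(C)C)CCO[Si](C)(C)C(C)(C)C)C=C1CO
A1 | alternative 1 | open-chain C5 alkenyl iodide (iodine trans to C15) with C6 aldehyde, C12 methyl ester, 4-methoxybenzyl ether on O8 and tert-butyldimethylsilyl ethers on O14 and O15 | I/C=C(/CO[Si](C)(C)C(C)(C)C)CC/C=C(/CO[Si](C)(C)C(C)(C)C)C[C@@H](OCc1ccc(OC)cc1)[C@@H](CC(=O)OC)C=O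
A2 | alternative 1 | trans-fused lactone macrocycle without C13, 4-methoxybenzyl ether on O8, tert-butyldimethylsilyl ethers on O14 and O15 | C1C(=O)O[C@@H]2/C=C(/CO[Si](C)(C)C(C)(C)C)CC/C=C(/CO[Si](C)(C)C(C)(C)C)C[C@@H](OCc3ccc(OC)cc3)[C@@H]12
A3 | alternative 2 | γ-lactone with the C5=C4–C3 allylic bromide chain on C6 and the C8(4-methoxybenzyloxy)–C9–C10=C1–C2 phenylsulfonyl chain on C7 | C1C(=O)O[C@H](/C=C(/CO[Si](C)(C)C(C)(C)C)CBr)[C@H]1[C@H](OCc2ccc(OC)cc2)C/C(CO[Si](C)(C)C(C)(C)C)=C\CS(=O)(=O)c2ccccc2
A4 | alternative 2 | lactone macrocycle with phenylsulfonyl on C2 (either C2 epimer), 4-methoxybenzyl ether on O8 | C1C(=O)O[C@@H]2/C=C(/CO[Si](C)(C)C(C)(C)C)CC(S(=O)(=O)c3ccccc3)/C=C(/CO[Si](C)(C)C(C)(C)C)C[C@@H](OCc3ccc(OC)cc3)[C@@H]12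
A5 | alternative 3 | (1R,6S)-3-{[(tert-butyldimethylsilyl)oxy]methyl}-6-{3-[(tert-butyldimethylsilyl)oxy]prop-1-en-2-yl}-1-{(E)-2-[(4-methoxybenzyl)oxy]ethenyl}cyclohex-2-en-1-ol (alkenyl groups cis) | O[C@]1(/C=C/OCc2ccc(OC)cc2)C=C(CO[Si](C)(C)C(C)(C)C)CC[C@H]1C(=C)CO[Si](C)(C)C(C)(C)C
A6 | alternative 3 | ten-membered cis,cis-dienone with C6 ketone and 4-methoxybenzyl ether on C8 | O=C1/C=C(/CO[Si](C)(C)C(C)(C)C)CC/C=C(/CO[Si](C)(C)C(C)(C)C)C[C@@H](OCc2ccc(OC)cc2)C1
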